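**Plan**

- Target: 4,6-dibromo-2,3-bis(methylsulfanyl)-1H-indole. The enabling feature is the benzo-ring bond C5–C6, which links a CH carbon (C5) to a C–Br carbon (C6), with the second bromine on C4 next to C3a.
- Retrosynthesis: the N–H is traced to N–tosyl, then C5–C6 is cut with HBr added back across it. This opens the benzo ring to a pyrrole carrying CH=CBr2 on C2 (future C7/C6) and C(Br)=CH2 on C3 (future C4/C5).
- The dibromoalkene goes back to a formyl group (CBr4/PPh3; formyl carbon from DMF) and the bromoalkene to an acetyl group. The two C–S bonds go back to MeSCl, which leaves 3-acetylpyrrole.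
- Forward: the five-membered ring is bought and substituted in the order C5–S, C2–CHO, C4–S, N–Ts. The two carbonyls are then turned into the bromoalkenes, the six-membered ring is closed by thermal 6π-electrocyclization with loss of HBr, and the tosyl group is removed.
- Stereochemistry: none. The target and all intermediates have no stereocentre and no stereogenic double bond.
- N-Tosyl is chosen over a carbamate because it survives the heat and HBr of the ring closure while still lowering the aromaticity of the pyrrole.

Key step: step 7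

Remark: 4,6-dibromo-1H-indole and 3-bromo-1H-pyrrole-2-carbaldehyde, which appear only in fallbacks, are taken to be purchasable. Pyrrole numbering is used up to compound 11 and indole numbering from compound 12 on (pyrrole C2, C3, C4, C5 become indole C7a, C3a, C3, C2).

**Route**

Step 1
Reactants: 1 3-acetylpyrrole; 2 dimethyl disulfide
Product: 3 1-[5-(methylsulfanyl)-1H-pyrrol-3-yl]ethan-1-one
Conditions: MeSSMe (0.55 equiv), SO2Cl2 (0.55 equiv), CH2Cl2, −20 °C; then 1, CH2Cl2, −78 °C → 0 °C
Reagents that add atoms: methanesulfenyl chloride, CSCl, made in the flask from dimethyl disulfide 2, CSSC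
Why: Electrophilic aromatic sulfenylation; a 3-acylpyrrole reacts at C5, the α-position whose σ-complex puts no positive charge on the acyl-bearing carbon, and one equivalent of sulfenyl chloride at low temperature should hold the reaction at monosubstitution.

Step 2
Reactants: 3 1-[5-(methylsulfanyl)-1H-pyrrol-3-yl]ethan-1-one
Product: 5 3-acetyl-5-(methylsulfanyl)-1H-pyrrole-2-carbaldehyde, via iminium chloride 4 (not isolated)
Conditions: POCl3, DMF, ClCH2CH2Cl, 0 °C → 60 °C; then H2O, 60 °C
Reagents that add atoms: N,N-dimethylformamide, CN(C)C=O; water, O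
Why: Vilsmeier–Haack formylation should go to the only free α-position (C2), which is activated through nitrogen by the C5 sulfide and is less crowded than C4, and acetylpyrroles are known to tolerate the chloroiminium reagent.

Step 3
Reactants: 5 3-acetyl-5-(methylsulfanyl)-1H-pyrrole-2-carbaldehyde; 2 dimethyl disulfide
Product: 6 3-acetyl-4,5-bis(methylsulfanyl)-1H-pyrrole-2-carbaldehyde
Conditions: MeSSMe (0.6 equiv), SO2Cl2 (0.6 equiv), CH2Cl2, −20 °C; then 5, CH2Cl2, −40 °C → rt
Reagents that add atoms: methanesulfenyl chloride, CSCl, made in the flask from dimethyl disulfide 2, CSSC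
Why: Electrophilic aromatic sulfenylation at the single remaining ring C–H (C4); the σ-complex carries its charge on C5, where nitrogen and the methylsulfanyl group both stabilise it, and on neither carbonyl-bearing carbon.

Step 4
Reactants: 6 3-acetyl-4,5-bis(methylsulfanyl)-1H-pyrrole-2-carbaldehyde
Product: 8 3-acetyl-1-(4-methylbenzenesulfonyl)-4,5-bis(methylsulfanyl)-1H-pyrrole-2-carbaldehyde, via sodium pyrrolide 7 (not isolated)
Conditions: NaH (1.05 equiv), THF, 0 °C; then TsCl, 0 °C → rt
Reagents that add atoms: 4-methylbenzenesulfonyl chloride, Cc1ccc(cc1)S(Cl)(=O)=O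
Why: N-Sulfonylation of a pyrrolide anion; the N–H flanked by two acyl groups is far more acidic than the methyl ketone, so one equivalent of NaH should deprotonate nitrogen only and avoid an intramolecular aldol between the acetyl and formyl groups.

Step 5
Reactants: 8 3-acetyl-1-(4-methylbenzenesulfonyl)-4,5-bis(methylsulfanyl)-1H-pyrrole-2-carbaldehyde; 9 carbon tetrabromide
Product: 10 1-[2-(2,2-dibromoethenyl)-1-(4-methylbenzenesulfonyl)-4,5-bis(methylsulfanyl)-1H-pyrrol-3-yl]ethan-1-one
Conditions: CBr4 (2 equiv), PPh3 (4 equiv), CH2Cl2, 0 °C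
Reagents that add atoms: carbon tetrabromide 9, BrC(Br)(Br)Br
Why: Ramirez dibromoolefination (first stage of the Corey–Fuchs sequence); the ylide Ph3P=CBr2 reacts with aldehydes much faster than with a hindered methyl ketone, and the conditions are neutral.

Step 6
Reactants: 10 1-[2-(2,2-dibromoethenyl)-1-(4-methylbenzenesulfonyl)-4,5-bis(methylsulfanyl)-1H-pyrrol-3-yl]ethan-1-one
Product: 11 3-(1-bromoethenyl)-2-(2,2-dibromoethenyl)-1-(4-methylbenzenesulfonyl)-4,5-bis(methylsulfanyl)-1H-pyrrole
Conditions: P(OPh)3, Br2, CH2Cl2, −60 °C; then Et3N, 10, −60 °C → reflux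
Reagents that add atoms: bromine, BrBr, delivered as bromotriphenoxyphosphonium bromide
Why: Conversion of an aryl methyl ketone into a 1-bromoalkene with a triphenyl phosphite–bromine reagent; the bromophosphonium salt activates the carbonyl oxygen, bromide adds, and amine-induced elimination expels triphenyl phosphate, while binding bromine to phosphorus before the substrate is added keeps free Br2 away from the sulfides.

Step 7
Reactants: 11 3-(1-bromoethenyl)-2-(2,2-dibromoethenyl)-1-(4-methylbenzenesulfonyl)-4,5-bis(methylsulfanyl)-1H-pyrrole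
Product: 13 4,6-dibromo-1-(4-methylbenzenesulfonyl)-2,3-bis(methylsulfanyl)-1H-indole, via tribromodihydroindole 12 (not isolated)
Conditions: 2,6-lutidine (1.5 equiv), BHT (cat.), degassed 1,2-dichlorobenzene, 170 °C, sealed tube, dark
Reagents that add atoms: none
Why: Proposed new method: on heating, the hexatriene C5H2=C4(Br)–C3a=C7a–C7H=C6Br2, whose central double bond is the pyrrole C2=C3 bond, should undergo a thermal disrotatory six-electron electrocyclization that forms the C5–C6 σ-bond and closes the six-membered carbocycle as the 5,6-dihydroindole 12. Compound 12 holds an allylic gem-dibromide at C6 beside the C5 methylene and should lose HBr at once (taken up by 2,6-lutidine), because this elimination creates the benzene ring of 13. The closest known reaction type is the thermal 6π-electrocyclization of 2,3-dialkenylpyrroles and 2,3-dialkenylindoles to indoles and carbazoles with aromatization by elimination or dehydrogenation; a gem-dibromo terminus has no precedent. No stereocentre arises in 12 (C5 is CH2, C6 is CBr2), so the sense of rotation is without consequence. The selectivity needed is retention of bromine at both C4 and C6, which the substrate secures because the C4 bromine stays vinylic and cannot be eliminated, while the C6 gem-dibromide can give up only one bromine. The N-sulfonyl group lowers the aromatic stabilisation of the pyrrole and steers the dibromovinyl terminus toward C3 (the reactive s-cis rotamer), which should offset the penalty of the inward bromine, and it withstands both the temperature and HBr.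

Step 8
Reactants: 13 4,6-dibromo-1-(4-methylbenzenesulfonyl)-2,3-bis(methylsulfanyl)-1H-indole
Product: 14 4,6-dibromo-2,3-bis(methylsulfanyl)-1H-indole
Conditions: KOH, THF/MeOH/H2O, 50 °C
Reagents that add atoms: none
Why: Base-mediated N-desulfonylation (nucleophilic attack at sulfur with the brominated indolide as leaving group, protonated by the hydroxylic solvent); aryl bromides and aryl methyl sulfides are inert to these conditions, and no acid is used that could cause sulfenyl migration.

**Compound list**

1 | 3-acetylpyrrole (1-(1H-pyrrol-3-yl)ethan-1-one) | CC(=O)c1cc[nH]c1 | starting material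
2 | dimethyl disulfide | CSSC | starting material
3 | 1-[5-(methylsulfanyl)-1H-pyrrol-3-yl]ethan-1-one | CC(=O)c1c[nH]c(SC)c1 | intermediate
4 | {[3-acetyl-5-(methylsulfanyl)-1H-pyrrol-2-yl]methylidene}dimethylazanium chloride | CC(=O)c1cc(SC)[nH]c1C=[N+](C)C.[Cl-] | intermediate
5 | 3-acetyl-5-(methylsulfanyl)-1H-pyrrole-2-carbaldehyde | CC(=O)c1cc(SC)[nH]c1C=O | intermediate
6 | 3-acetyl-4,5-bis(methylsulfanyl)-1H-pyrrole-2-carbaldehyde | CC(=O)c1c(SC)c(SC)[nH]c1C=O | intermediate
7 | sodium 3-acetyl-2-formyl-4,5-bis(methylsulfanyl)pyrrol-1-ide | CC(=O)c1c(SC)c(SC)[n-]c1C=O.[Na+] | intermediate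
8 | 3-acetyl-1-(4-methylbenzenesulfonyl)-4,5-bis(methylsulfanyl)-1H-pyrrole-2-carbaldehyde | CC(=O)c1c(SC)c(SC)n(c1C=O)S(=O)(=O)c1ccc(C)cc1 | intermediate
9 | carbon tetrabromide | BrC(Br)(Br)Br | starting material
10 | 1-[2-(2,2-dibromoethenyl)-1-(4-methylbenzenesulfonyl)-4,5-bis(methylsulfanyl)-1H-pyrrol-3-yl]ethan-1-one | CC(=O)c1c(SC)c(SC)n(c1C=C(Br)Br)S(=O)(=O)c1ccc(C)cc1 | intermediate
11 | 3-(1-bromoethenyl)-2-(2,2-dibromoethenyl)-1-(4-methylbenzenesulfonyl)-4,5-bis(methylsulfanyl)-1H-pyrrole | C=C(Br)c1c(SC)c(SC)n(c1C=C(Br)Br)S(=O)(=O)c1ccc(C)cc1 | intermediate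
12 | 4,6,6-tribromo-1-(4-methylbenzenesulfonyl)-2,3-bis(methylsulfanyl)-5,6-dihydro-1H-indole | CSC1=C(SC)C2=C(Br)CC(Br)(Br)C=C2N1S(=O)(=O)c1ccc(C)cc1 | intermediate
13 | 4,6-dibromo-1-(4-methylbenzenesulfonyl)-2,3-bis(methylsulfanyl)-1H-indole | CSc1c(SC)c2c(Br)cc(Br)cc2n1S(=O)(=O)c1ccc(C)cc1 | intermediate
14 | 4,6-dibromo-2,3-bis(methylsulfanyl)-1H-indole | CSc1[nH]c2cc(Br)cc(Br)c2c1SC | target

**Step count and risks**

Total step count: 8. Longest linear sequence: 8 steps (from 1 to 14).

Steps most likely to fail:

1. Step 7. The ring closure may be too slow below the temperature at which the tribromotriene breaks down (dehydrobromination of the dibromovinyl group, radical loss of bromine), because the inward bromine of the CBr2 terminus raises the barrier. The fallback gives up the benzo-ring closure and places the sulfides on a preformed indole by known electrophilic sulfenylation. It sets out from dimethyl disulfide 2, which is converted into MeSCl as in step 1. One equivalent is added at −78 °C to purchased 4,6-dibromo-1H-indole F1 in CH2Cl2 and should give 4,6-dibromo-3-(methylsulfanyl)-1H-indole F2 by attack at C3. A second equivalent at 0 °C to rt should sulfenylate C2 (attack at C3 followed by 1,2-shift of sulfur) and return to the route at the target 14.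

2. Step 6. Activation of the hindered, twisted ketone may be incomplete, or the reaction may stop at or run on to the gem-dibromide. The fallback sets out from 10 and replaces carbonyl activation by a Barton-type vinyl halide synthesis. Ketone 10 is condensed with 1,2-bis(tert-butyldimethylsilyl)hydrazine under Sc(OTf)3 catalysis to the N-silyl hydrazone 1-{1-[2-(2,2-dibromoethenyl)-1-(4-methylbenzenesulfonyl)-4,5-bis(methylsulfanyl)-1H-pyrrol-3-yl]ethylidene}-2-(tert-butyldimethylsilyl)hydrazine F3, which avoids free hydrazine and so spares the N-tosyl group. Oxidation of F3 with bromine and 2-tert-butyl-1,1,3,3-tetramethylguanidine in CH2Cl2 at −10 °C should release nitrogen and give the 1-bromoalkene, coming back to the route at 11.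

3. Step 2. Formylation may occur at C4 in place of C2, or the chloroiminium reagent may attack the enol of the acetyl group. The fallback fixes the regiochemistry by starting from a pyrrole that already carries the C2 formyl group and a C3 handle. It sets out from dimethyl disulfide 2: MeSCl (2.2 equiv) is added to purchased 3-bromo-1H-pyrrole-2-carbaldehyde F4, in which C4 and C5 are the only free positions. Sulfenylation should pass through 3-bromo-4-(methylsulfanyl)-1H-pyrrole-2-carbaldehyde F5 to 3-bromo-4,5-bis(methylsulfanyl)-1H-pyrrole-2-carbaldehyde F6. Tosylation (TsCl, Et3N, DMAP, CH2Cl2) should give 3-bromo-1-(4-methylbenzenesulfonyl)-4,5-bis(methylsulfanyl)-1H-pyrrole-2-carbaldehyde F7. Stille coupling of F7 with tributyl(1-ethoxyethenyl)stannane (Pd(PPh3)4, toluene, 100 °C) should give 3-(1-ethoxyethenyl)-1-(4-methylbenzenesulfonyl)-4,5-bis(methylsulfanyl)-1H-pyrrole-2-carbaldehyde F8. Hydrolysis of the enol ether (1 M HCl, THF, rt) then returns to the route at 8, bypassing steps 1 to 4.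

**Further compounds**

F1 | step 7 | 4,6-dibromo-1H-indole | Brc1cc(Br)c2cc[nH]c2c1
F2 | step 7 | 4,6-dibromo-3-(methylsulfanyl)-1H-indole | CSc1c[nH]c2cc(Br)cc(Br)c12
F3 | step 6 | 1-{1-[2-(2,2-dibromoethenyl)-1-(4-methylbenzenesulfonyl)-4,5-bis(methylsulfanyl)-1H-pyrrol-3-yl]ethylidene}-2-(tert-butyldimethylsilyl)hydrazine | CC(=NN[Si](C)(C)C(C)(C)C)c1c(SC)c(SC)n(c1C=C(Br)Br)S(=O)(=O)c1ccc(C)cc1
F4 | step 2 | 3-bromo-1H-pyrrole-2-carbaldehyde | O=Cc1[nH]ccc1Br
F5 | step 2 | 3-bromo-4-(methylsulfanyl)-1H-pyrrole-2-carbaldehyde | CSc1c[nH]c(C=O)c1Br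
F6 | step 2 | 3-bromo-4,5-bis(methylsulfanyl)-1H-pyrrole-2-carbaldehyde | CSc1[nH]c(C=O)c(Br)c1SC
F7 | step 2 | 3-bromo-1-(4-methylbenzenesulfonyl)-4,5-bis(methylsulfanyl)-1H-pyrrole-2-carbaldehyde | CSc1c(SC)c(Br)c(C=O)n1S(=O)(=O)c1ccc(C)cc1
F8 | step 2 | 3-(1-ethoxyethenyl)-1-(4-methylbenzenesulfonyl)-4,5-bis(methylsulfanyl)-1H-pyrrole-2-carbaldehyde | CCOC(=C)c1c(SC)c(SC)n(c1C=O)S(=O)(=O)c1ccc(C)cc1
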